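At the last reading of this flask there was more isomer of the product than target, 60.8 % against 23.5 % at 2.50 h, and I wanted to know what would become of that lead.

| setting | north-east | flask |
|---|---|---|
| solid substrate | 0.010 M | 0.010 M |
| catalyst | 0.20 mM | 0.20 mM |
| remark | the very flask that is asked about, followed so far |  |
| time |  | 8.0 h |

- north-east (time / h: target / %, isomer of the product / %): 0.200: 4.2, 3.4; 0.333: 4.2, 7.6; 0.417: 5.3, 8.5; 0.667: 9.5, 17.3; 1.00: 13.3, 32.4; 1.50: 19.7, 46.9; 2.50: 23.5, 60.8

(scatter of a reading: 1 percentage point)

- ratio of target to isomer of the product at 3.0 min
- ratio of target to isomer of the product at 40 min
- ratio of target to isomer of the product at 8.0 h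
- which of target and isomer of the product there is more of at 8.0 h

- given per volume of solution although it is solid: solid substrate
- at the start none of the solid substrate is in solution

I treated the end as a small correction to that last reading. The two products then fell short of the charge by 15.7 %, and I assumed that this remainder would appear as these two products. My first way let it divide as the two products stood at that reading, in the ratio 0.387, which gave 27.9 % target. For my second way I took the target gained per isomer of the product gained between 1.00 h and 2.50 h, which I call the late split, a selectivity factor, and it came to 0.359. Sharing the remainder between the two products in that ratio gave 27.6 % target, so a ratio of 0.381.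

The two ways stood 0.30 percentage points apart, while a reading scatters by 1 point. Still, I distrusted the first, since its ratio carries the early readings, such as 1.24 at 0.200 h, which is higher than the late split. The target beyond what the late split accounts for, the head start, was 1.7 points at 2.50 h. The ratio at 40 min I simply read as 0.549; 3.0 min lies before the first reading, and I gave it no number.

For the ratio at 3.0 min, 40 min and 8.0 h the forecast gave 4, 0.52 and 0.38, with isomer of the product ahead, “assuming no slow drain”.

In the same order the flask gave 2.75, 0.504 and 0.386, with isomer of the product ahead, 72.1 % against 27.8 % of target.

    starting material ⇌ other conformer (K = 1.80, k = 0.00490 s⁻¹)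
    starting material + catalyst → catalyst + target (k = 14.0 M⁻¹ s⁻¹)
    catalyst + other conformer → catalyst + isomer of the product (k = 23.0 M⁻¹ s⁻¹)
    catalyst ⇌ dormant form (K = 15.0, k = 0.00990 s⁻¹)
    solid substrate ⇌ starting material, rate k5*(cs5 - [starting material]) while solid is left; crystals form when [starting material] > cs5 (solubility = 3.90 mM, k = 0.00200 s⁻¹)

Of the charged solid substrate, 0.039 % was still there, solid or dissolved, at 8.00 h. With the late split of 0.359, the head start in this flask at 8.00 h was 2 points, against 1.7 points at 2.50 h. In the neighbouring flask, charged with 0.0025 M of solid substrate, the ratio at 8.00 h was 0.424, and the same split leaves a head start of 4.6 points.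

The data were generated by integration for substances that don't exist, and the scatter is random.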